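Cordycicadin B is cut at C3, the ring-fusion carbon that carries both the butyrolactone oxygen and the C2–C1 acyl arm of the ten-membered lactone. This 1,2-oxygen/acyl pattern is what a carboxylate and carbon monoxide add across a C2=C3 alkene. One oxidative palladium cascade therefore forms O–C3, C2–C1 and C1–O9, closes the five-membered and the ten-membered lactone together, and sets C3. Its precursor is an acyclic 2-furyl-3-vinyl carboxylic acid lacking C1, with free C9 hydroxyl, C6 masked as a dioxolane and the side-chain carbinol silylated. Its C4 and C12 centres come from a dual iridium/isothiourea allylation that joins two chiral-pool fragments.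

Key step: step 14

Numbering:
- C1 is the macrolactone carbonyl and C2 its α-methylene.
- C3 and C4 are the ring-fusion carbons; C3 is oxygenated.
- C5 is a methylene, C6 the ketone, and C7 and C8 are methylenes.
- C9 is the methyl carbinol and C10 its methyl.
- C11 is the butyrolactone carbonyl and C12 the furyl-bearing carbon.
- Ring A is O–C3–C4–C12–C11. Ring B is C1–C9 plus the ester oxygen.
- The target is 3S,4S,9R,12S with an R side-chain carbinol. H3, H4 and H12 lie on one face of ring A, so the butyrolactone is all-cis.

Assumption: the catalyst antipodes in step 12 are assigned from the accepted models ((S)-BTM leaves the Si face of C12 open in its O···S-locked Z-enolate; the (Sa,S,S) ligand is taken to direct attack to the Re face of C4), and because the two catalysts act independently and both antipodes of each are commercial, a wrong assignment is mended by exchanging one antipode.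

Remark: C12 is enolizable and sits in the crowded cis arrangement, and the C3 acyloxy group is β to C1, so no step after the C12 centre is set uses more than a brief, cold hydroxide treatment that ends at a carboxylate.

Step 1
Reactants: 1 (R)-butane-1,3-diol
Product: 2 (R)-4-iodobutan-2-ol
Conditions: PPh3, imidazole, I2, CH2Cl2, 0 °C
Reagents that add atoms: iodine, [I][I]
Why: Garegg–Samuelsson (Appel-type) iodination is much faster at the unhindered primary hydroxyl than at the secondary one, and the carbinol stereocentre is not touched.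

Step 2
Reactants: 2 (R)-4-iodobutan-2-ol
Product: 3 (R)-tert-butyl[(4-iodobutan-2-yl)oxy]dimethylsilane
Conditions: TBSCl, imidazole, DMF, 23 °C
Reagents that add atoms: tert-butyldimethylsilyl chloride, CC(C)(C)[Si](C)(C)Cl
Why: Standard silylation of a secondary alcohol gives an ether that withstands the organolithium, zinc, hydroxide and buffered fluoride steps ahead and falls only in the final acid treatment.

Step 3
Reactants: 4 furan; 3 (R)-tert-butyl[(4-iodobutan-2-yl)oxy]dimethylsilane
Product: 6 (R)-tert-butyl{[4-(furan-2-yl)butan-2-yl]oxy}dimethylsilane, via 2-lithiofuran 5 (not isolated)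
Conditions: furan (2 equiv), n-BuLi, THF, −78 → 0 °C; then 3, DMPU, 0 → 23 °C
Reagents that add atoms: none
Why: α-Lithiation of furan followed by SN2 alkylation with a primary iodide is a standard way to 2-alkylfurans, and the excess of volatile furan suppresses double alkylation.

Step 4
Reactants: 6 (R)-tert-butyl{[4-(furan-2-yl)butan-2-yl]oxy}dimethylsilane
Product: 9 ethyl 2-{5-[(3R)-3-(tert-butyldimethylsilyloxy)butyl]furan-2-yl}acetate, via furyllithium 7 (not isolated), via furylzinc chloride 8 (not isolated)
Conditions: n-BuLi, THF, 0 °C; ZnCl2, 0 °C; Ni(acac)2 (5 mol %), PPh3 (10 mol %), BrCH2CO2Et, THF/NMP, 23 °C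
Reagents that add atoms: ethyl bromoacetate, CCOC(=O)CBr
Why: The one free α-position of the 2-alkylfuran is lithiated selectively, and after transmetalation to zinc the Negishi-type nickel-catalysed coupling of (hetero)arylzinc chlorides with ethyl bromoacetate gives the arylacetic ester without attack on the ester carbonyl.

Step 5
Reactants: 9 ethyl 2-{5-[(3R)-3-(tert-butyldimethylsilyloxy)butyl]furan-2-yl}acetate
Product: 10 2-{5-[(3R)-3-(tert-butyldimethylsilyloxy)butyl]furan-2-yl}acetic acid
Conditions: LiOH, THF/MeOH/H2O, 0 → 23 °C; then 0.5 M HCl to pH 4, 0 °C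
Reagents that add atoms: lithium hydroxide, [Li+].[OH-]
Why: Plain saponification of an unhindered ethyl ester, to which the secondary TBS ether and the furan are inert.

Step 6
Reactants: 10 2-{5-[(3R)-3-(tert-butyldimethylsilyloxy)butyl]furan-2-yl}acetic acid
Product: 11 pentafluorophenyl 2-{5-[(3R)-3-(tert-butyldimethylsilyloxy)butyl]furan-2-yl}acetate
Conditions: C6F5OH, DCC, CH2Cl2, 0 → 23 °C
Reagents that add atoms: pentafluorophenol, Oc1c(F)c(F)c(F)c(F)c1F
Why: Carbodiimide esterification with the acidic phenol gives the activated aryl ester whose aryloxide can leave and later return, as the isothiourea catalysis of the coupling step requires.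

Step 7
Reactants: 12 (R)-γ-valerolactone
Product: 13 (4R)-4-hydroxy-N-methoxy-N-methylpentanamide
Conditions: MeNH(OMe)·HCl, AlMe3, CH2Cl2, 0 → 23 °C
Reagents that add atoms: N,O-dimethylhydroxylamine hydrochloride, CNOC.Cl
Why: Weinreb amidation, in which the aluminium amide opens the lactone at the acyl carbon so that the C9 stereocentre from the chiral pool is untouched, and the hydroxy amide is silylated at once to forestall relactonization.

Step 8
Reactants: 13 (4R)-4-hydroxy-N-methoxy-N-methylpentanamide
Product: 14 (4R)-N-methoxy-N-methyl-4-(triethylsilyloxy)pentanamide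
Conditions: TESCl, imidazole, CH2Cl2, 0 °C
Reagents that add atoms: chlorotriethylsilane, CC[Si](Cl)(CC)CC
Why: Standard silylation, with TES chosen for C9 because it can later be taken off in the presence of the side-chain TBS ether, which a second TBS group would not allow.

Step 9
Reactants: 14 (4R)-N-methoxy-N-methyl-4-(triethylsilyloxy)pentanamide
Product: 15 (7R)-7-(triethylsilyloxy)oct-1-en-4-one
Conditions: allylMgBr, THF, −78 → −20 °C; cold pH 7 buffer
Reagents that add atoms: allylmagnesium bromide, C=CC[Mg]Br
Why: Weinreb ketone synthesis, in which the N-methoxy-N-methylamide stops the Grignard addition at the ketone stage and a cold neutral quench keeps the allyl ketone unconjugated.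

Step 10
Reactants: 15 (7R)-7-(triethylsilyloxy)oct-1-en-4-one
Product: 16 2-allyl-2-[(3R)-3-(triethylsilyloxy)butyl]-1,3-dioxolane
Conditions: (TMSOCH2)2, TMSOTf (5 mol %), CH2Cl2, −78 → −40 °C; pyridine quench
Reagents that add atoms: 1,2-bis(trimethylsilyloxy)ethane, C[Si](C)(C)OCCO[Si](C)(C)C
Why: Noyori ketalization is aprotic and runs at low temperature, so the β,γ-alkene does not move into conjugation and the TES ether stays, the primary silyl ether of the reagent closing the dioxolane faster than the hindered C9 silyl ether could interfere.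

Step 11
Reactants: 16 2-allyl-2-[(3R)-3-(triethylsilyloxy)butyl]-1,3-dioxolane
Product: 17 tert-butyl (2E)-4-{2-[(3R)-3-(triethylsilyloxy)butyl]-1,3-dioxolan-2-yl}but-2-en-1-yl carbonate
Conditions: allyl tert-butyl carbonate (4 equiv), second-generation Hoveyda–Grubbs catalyst (3 mol %), CH2Cl2, 40 °C
Reagents that add atoms: allyl tert-butyl carbonate, C=CCOC(=O)OC(C)(C)C
Why: Olefin cross-metathesis of an unhindered terminal alkene with an excess of the allylic carbonate is driven by loss of ethene and gives mainly the E-alkene that the next step needs, the minor Z-isomer being removed by chromatography or left behind because it ionizes more slowly.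

Step 12
Reactants: 11 pentafluorophenyl 2-{5-[(3R)-3-(tert-butyldimethylsilyloxy)butyl]furan-2-yl}acetate; 17 tert-butyl (2E)-4-{2-[(3R)-3-(triethylsilyloxy)butyl]-1,3-dioxolan-2-yl}but-2-en-1-yl carbonate
Product: 19 (2S,3R)-2-{5-[(3R)-3-(tert-butyldimethylsilyloxy)butyl]furan-2-yl}-3-({2-[(3R)-3-(triethylsilyloxy)butyl]-1,3-dioxolan-2-yl}methyl)pent-4-enoic acid, via pentafluorophenyl ester 18 (not isolated)
Conditions: cyclometalated catalyst preformed from [Ir(cod)Cl]2 (2 mol %), (Sa,S,S)-BINOL-derived N,N-bis[1-(2-methoxyphenyl)ethyl]phosphoramidite (4 mol %) and n-PrNH2 (volatiles removed), (S)-BTM (10 mol %), i-Pr2NEt, THF, 0 → 23 °C; then LiOH, THF/H2O, 0 °C; then 0.5 M HCl to pH 4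
Reagents that add atoms: lithium hydroxide, [Li+].[OH-]
Why: Known cooperative iridium/isothiourea catalysis for the branched allylation of arylacetic pentafluorophenyl esters, in which the iridium phosphoramidite ionizes 17 to an allyl complex attacked anti to the metal at the substituted terminus on the Re face of C4 (4R in 18) while (S)-BTM turns 11 into a Z-configured C1-ammonium enolate open on the Si face of C12 (12S), the released tert-butoxide being a non-nucleophilic base and pentafluorophenoxide freeing the isothiourea, after which cold LiOH cleaves the activated ester so fast that the poorly enolizable carboxylate is reached before C12 can epimerize.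

Step 13
Reactants: 19 (2S,3R)-2-{5-[(3R)-3-(tert-butyldimethylsilyloxy)butyl]furan-2-yl}-3-({2-[(3R)-3-(triethylsilyloxy)butyl]-1,3-dioxolan-2-yl}methyl)pent-4-enoic acid
Product: 20 (2S,3R)-2-{5-[(3R)-3-(tert-butyldimethylsilyloxy)butyl]furan-2-yl}-3-({2-[(3R)-3-hydroxybutyl]-1,3-dioxolan-2-yl}methyl)pent-4-enoic acid
Conditions: HF·pyridine, pyridine, THF, 0 °C
Reagents that add atoms: none
Why: Selective desilylation, since under pyridine-buffered HF the less hindered triethylsilyl ether is cleaved well before the secondary TBS ether and the buffered medium leaves the dioxolane, the furan and the C12 centre alone.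

Step 14
Reactants: 20 (2S,3R)-2-{5-[(3R)-3-(tert-butyldimethylsilyloxy)butyl]furan-2-yl}-3-({2-[(3R)-3-hydroxybutyl]-1,3-dioxolan-2-yl}methyl)pent-4-enoic acid
Product: 23 C6-dioxolane side-chain-TBS cordycicadin B (cis-fused dilactone; 3S,4S,9R,12S), via alkylpalladium lactone 21 (not isolated), via acylpalladium lactone 22 (not isolated)
Conditions: Pd(OAc)2 (15 mol %), p-benzoquinone (2 equiv), CO (1 atm), 4 Å MS, ClCH2CH2Cl, 30 °C; 20 added by syringe pump over 12 h, final 1 mM
Reagents that add atoms: carbon monoxide, [C-]#[O+]
Why: Proposed new method: divalent palladium binds the C2=C3 alkene of 20, the C11 carboxyl group adds to C3 anti to the metal to give the primary alkylpalladium 21, CO inserts into its C2–Pd bond faster than β-hydride loss to give acylpalladium 22, the C9 hydroxyl is acylated at C1, and the zerovalent palladium set free is reoxidized by benzoquinone, which takes up the two protons given off by 20. The closest known reaction types are the oxypalladation/alkoxycarbonylation of alkenols and pent-4-enoic acids with capture by an external alcohol and the tandem oxypalladation/alkoxycarbonylative macrolactonization of alkene diols, whereas a carboxylic acid as first nucleophile combined with closure of a ten-membered ring has not been shown. Ring A closes 5-exo-trig at the substituted alkene carbon and ring B closes by intramolecular acyl substitution of the C9 hydroxyl at the acyl–palladium carbon C1. C3 is controlled by C4: in the reactive rotamer the C4–C5 bond lies near the alkene plane, the C12 arm with the carboxyl group covers one face and only C4–H looks at the other, so palladium takes the open face and oxygen arrives from the C12 side, which places C2 cis to C5 (3S), while the rotamer with C4–H in the plane, which leads to the trans lactone, would press the metal against the neopentyl-like ketal arm. Since acyloxypalladation is reversible this kinetic preference counts only if CO insertion is fast, hence the CO-saturated medium, and its size remains the open point of the plan. The chemoselectivity needed is secured by the substrate, because the acid stands 1,5 to the alkene whereas the C9 hydroxyl could reach it only through an eight-membered ring, the other carbinol is silylated, the C6 ketal keeps the C9 hydroxyl from hiding as a hemiketal, no external nucleophile is present, slow addition keeps 22 dilute against oligomerization, and the cis fusion turns the C2 acyl arm and the C5 chain to the same face.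

Step 15
Reactants: 23 C6-dioxolane side-chain-TBS cordycicadin B
Product: 24 cordycicadin B
Conditions: 2 M aq HCl/THF (1:3), 23 °C
Reagents that add atoms: water, O
Why: Acid hydrolysis removes the dioxolane (helped by the change of C6 to a trigonal centre in the medium ring) and the TBS ether in one operation, and acid rather than base or fluoride ion is used because C12 is enolizable and the C3 acyloxy group is β to C1, while both lactones and the 2,5-disubstituted furan tolerate dilute acid at room temperature.

Compound list

1 | (R)-butane-1,3-diol | C[C@@H](O)CCO | starting material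
2 | (R)-4-iodobutan-2-ol | ICC[C@@H](C)O | intermediate
3 | (R)-tert-butyl[(4-iodobutan-2-yl)oxy]dimethylsilane | ICC[C@@H](C)O[Si](C)(C)C(C)(C)C | intermediate
4 | furan | c1ccoc1 | starting material
5 | 2-lithiofuran | [Li]c1ccco1 | intermediate (not isolated)
6 | (R)-tert-butyl{[4-(furan-2-yl)butan-2-yl]oxy}dimethylsilane | o1cccc1CC[C@@H](C)O[Si](C)(C)C(C)(C)C | intermediate
7 | {5-[(3R)-3-(tert-butyldimethylsilyloxy)butyl]furan-2-yl}lithium | [Li]c1ccc(CC[C@@H](C)O[Si](C)(C)C(C)(C)C)o1 | intermediate (not isolated)
8 | {5-[(3R)-3-(tert-butyldimethylsilyloxy)butyl]furan-2-yl}zinc chloride | Cl[Zn]c1ccc(CC[C@@H](C)O[Si](C)(C)C(C)(C)C)o1 | intermediate (not isolated)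
9 | ethyl 2-{5-[(3R)-3-(tert-butyldimethylsilyloxy)butyl]furan-2-yl}acetate | CCOC(=O)Cc1ccc(CC[C@@H](C)O[Si](C)(C)C(C)(C)C)o1 | intermediate
10 | 2-{5-[(3R)-3-(tert-butyldimethylsilyloxy)butyl]furan-2-yl}acetic acid | OC(=O)Cc1ccc(CC[C@@H](C)O[Si](C)(C)C(C)(C)C)o1 | intermediate
11 | pentafluorophenyl 2-{5-[(3R)-3-(tert-butyldimethylsilyloxy)butyl]furan-2-yl}acetate | O=C(Cc1ccc(CC[C@@H](C)O[Si](C)(C)C(C)(C)C)o1)Oc1c(F)c(F)c(F)c(F)c1F | intermediate
12 | (R)-γ-valerolactone, (5R)-5-methyloxolan-2-one | C[C@@H]1CCC(=O)O1 | starting material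
13 | (4R)-4-hydroxy-N-methoxy-N-methylpentanamide | C[C@@H](O)CCC(=O)N(C)OC | intermediate
14 | (4R)-N-methoxy-N-methyl-4-(triethylsilyloxy)pentanamide | C[C@@H](O[Si](CC)(CC)CC)CCC(=O)N(C)OC | intermediate
15 | (7R)-7-(triethylsilyloxy)oct-1-en-4-one | C[C@@H](O[Si](CC)(CC)CC)CCC(=O)CC=C | intermediate
16 | 2-allyl-2-[(3R)-3-(triethylsilyloxy)butyl]-1,3-dioxolane | C[C@@H](O[Si](CC)(CC)CC)CCC1(CC=C)OCCO1 | intermediate
17 | tert-butyl (2E)-4-{2-[(3R)-3-(triethylsilyloxy)butyl]-1,3-dioxolan-2-yl}but-2-en-1-yl carbonate | C[C@@H](O[Si](CC)(CC)CC)CCC1(C/C=C/COC(=O)OC(C)(C)C)OCCO1 | intermediate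
18 | pentafluorophenyl (2S,3R)-2-{5-[(3R)-3-(tert-butyldimethylsilyloxy)butyl]furan-2-yl}-3-({2-[(3R)-3-(triethylsilyloxy)butyl]-1,3-dioxolan-2-yl}methyl)pent-4-enoate | O=C(Oc1c(F)c(F)c(F)c(F)c1F)[C@H](c1ccc(CC[C@@H](C)O[Si](C)(C)C(C)(C)C)o1)[C@@H](C=C)CC1(CC[C@@H](C)O[Si](CC)(CC)CC)OCCO1 | intermediate (not isolated)
19 | (2S,3R)-2-{5-[(3R)-3-(tert-butyldimethylsilyloxy)butyl]furan-2-yl}-3-({2-[(3R)-3-(triethylsilyloxy)butyl]-1,3-dioxolan-2-yl}methyl)pent-4-enoic acid | OC(=O)[C@H](c1ccc(CC[C@@H](C)O[Si](C)(C)C(C)(C)C)o1)[C@@H](C=C)CC1(CC[C@@H](C)O[Si](CC)(CC)CC)OCCO1 | intermediate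
20 | (2S,3R)-2-{5-[(3R)-3-(tert-butyldimethylsilyloxy)butyl]furan-2-yl}-3-({2-[(3R)-3-hydroxybutyl]-1,3-dioxolan-2-yl}methyl)pent-4-enoic acid (C1-nor seco hydroxy acid; 12S,4R,9R) | OC(=O)[C@H](c1ccc(CC[C@@H](C)O[Si](C)(C)C(C)(C)C)o1)[C@@H](C=C)CC1(CC[C@@H](C)O)OCCO1 | intermediate
21 | alkylpalladium lactone: ring A closed (3R,4S,12S), C2 bound to Pd(OAc), C9 hydroxyl free | C[C@@H](O)CCC2(OCCO2)C[C@@H]3[C@H](C[Pd]OC(C)=O)OC(=O)[C@@H]3c1ccc(CC[C@@H](C)O[Si](C)(C)C(C)(C)C)o1 | intermediate (not isolated)
22 | acylpalladium lactone: as 21 with CO inserted, C1(=O) bound to Pd(OAc) | C[C@@H](O)CCC2(OCCO2)C[C@@H]3[C@H](CC(=O)[Pd]OC(C)=O)OC(=O)[C@@H]3c1ccc(CC[C@@H](C)O[Si](C)(C)C(C)(C)C)o1 | intermediate (not isolated)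
23 | protected cordycicadin B: ring A γ-lactone cis-fused at C3–C4 to ring B ten-membered lactone, C6 spiro-1,3-dioxolane, C9 methyl, C12 5-[(3R)-3-(tert-butyldimethylsilyloxy)butyl]furan-2-yl; 3S,4S,9R,12S | C[C@@H]1CCC2(OCCO2)C[C@@H]3[C@H](CC(=O)O1)OC(=O)[C@@H]3c1ccc(CC[C@@H](C)O[Si](C)(C)C(C)(C)C)o1 | intermediate
24 | cordycicadin B (3S,4S,9R,12S; side-chain carbinol R) | C[C@@H]1CCC(=O)C[C@@H]2[C@H](CC(=O)O1)OC(=O)[C@@H]2c1ccc(CC[C@@H](C)O)o1 | target

Total step count: 15. Longest linear sequence: 10 steps (steps 1–6 and 12–15). The second branch (steps 7–11) joins at step 12.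

Steps most likely to fail

1. Step 14.
- What may go wrong: capture of the acyl–palladium by the C9 hydroxyl may be slower than oligomerization or β-hydride loss. Reversal of the acyloxypalladation may also erode the facial selectivity at C3.
- Fallback: it sets out from 20 and comes back at 23, cutting the cascade into known operations. 20 is carbonylated at ordinary concentration (0.05 M) with Pd(OAc)2, benzoquinone and CO in THF containing a large excess of benzyl alcohol. This is the established oxypalladation/alkoxycarbonylation with an external alcohol, and it gives the hydroxy lactone benzyl ester F1. At this stage C3 epimers can be separated. Hydrogenolysis (H2, Pd/C, EtOAc) gives the seco hydroxy acid F2. Because the C3 acyloxy group is β to C1, the ring is then closed without base by Kita–Trost macrolactonization. Ethoxyacetylene with [RuCl2(p-cymene)]2 gives the 1-ethoxyvinyl ester F3. With catalytic camphorsulfonic acid at high dilution in ClCH2CH2Cl, F3 acylates the C9 hydroxyl to give 23.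

2. Step 12.
- What may go wrong: the alkyl-substituted allyl unit with its β-quaternary ketal carbon lies at the edge of what this dual catalysis has handled. Ionization may be slow, the branched to linear preference may be eroded, and the activated ester may partly epimerize at C12.
- Fallback: it sets out from 16 and 10 and comes back at 19.
  - Z-selective cross-metathesis of 16 with (Z)-but-2-ene-1,4-diol [Ru(S2C6H2Cl2)(SIMes)(=CHC6H4-2-Oi-Pr)] gives the (Z)-allylic alcohol F4.
  - DCC/DMAP esterification of F4 with 10 gives the (Z)-allylic furylacetate F5.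
  - KHMDS and TMSCl (THF, −78 °C) give the conjugated Z(O)-silyl ketene acetal F6.
  - On warming, the Ireland–Claisen rearrangement of F6 through a chair gives, from a Z-alkene, the required anti relation of furyl group and C5 arm.
  - After aqueous work-up, 19 is obtained together with its (12R,4S) diastereomer F7, because the absolute sense is not controlled.
  - The pair is parted by the isothiourea-catalysed acyl-transfer kinetic resolution of 2-arylalkanoic acids [(R)-BTM, pivalic anhydride, di(naphthalen-1-yl)methanol, i-Pr2NEt, CH2Cl2]. By analogy this esterifies the (12R) acid to the di(naphthalen-1-yl)methyl ester F8 and leaves 19. At best half of the material is used.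

3. Step 4.
- What may go wrong: homocoupling of the furylzinc reagent, its protonation, or reduction of the bromoacetate may outrun the cross-coupling.
- Fallback: it sets out from 6 and comes back at 9 with reversed polarity. Bromination of the free α-position (NBS, DMF, 0 °C) gives the 2-bromofuran F9, which is used at once. Palladium-catalysed α-arylation of the Reformatsky reagent BrZnCH2CO2Et [Pd(dba)2, P(t-Bu)3, THF, 23 °C] then gives 9.

Further compounds

F1 | step 14 | benzyl ester of the C1 acid: ring A closed (3S,4S,12S), C2–C1(=O)OBn, C9 hydroxyl free, C6 dioxolane, side-chain TBS ether | C[C@@H](O)CCC2(OCCO2)C[C@@H]3[C@H](CC(=O)OCc4ccccc4)OC(=O)[C@@H]3c1ccc(CC[C@@H](C)O[Si](C)(C)C(C)(C)C)o1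
F2 | step 14 | seco hydroxy acid: as F1 with free C1 carboxylic acid | C[C@@H](O)CCC2(OCCO2)C[C@@H]3[C@H](CC(=O)O)OC(=O)[C@@H]3c1ccc(CC[C@@H](C)O[Si](C)(C)C(C)(C)C)o1
F3 | step 14 | 1-ethoxyvinyl ester of F2 | C[C@@H](O)CCC2(OCCO2)C[C@@H]3[C@H](CC(=O)OC(=C)OCC)OC(=O)[C@@H]3c1ccc(CC[C@@H](C)O[Si](C)(C)C(C)(C)C)o1
F4 | step 12 | (2Z)-4-{2-[(3R)-3-(triethylsilyloxy)butyl]-1,3-dioxolan-2-yl}but-2-en-1-ol | C[C@@H](O[Si](CC)(CC)CC)CCC1(C/C=C\CO)OCCO1
F5 | step 12 | (2Z)-4-{2-[(3R)-3-(triethylsilyloxy)butyl]-1,3-dioxolan-2-yl}but-2-en-1-yl 2-{5-[(3R)-3-(tert-butyldimethylsilyloxy)butyl]furan-2-yl}acetate | O=C(Cc1ccc(CC[C@@H](C)O[Si](C)(C)C(C)(C)C)o1)OC/C=C\CC1(CC[C@@H](C)O[Si](CC)(CC)CC)OCCO1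
F6 | step 12 | trimethylsilyl ketene acetal of F5, furyl group cis to the silyloxy group | C[Si](C)(C)O/C(=C\c1ccc(CC[C@@H](C)O[Si](C)(C)C(C)(C)C)o1)OC/C=C\CC1(CC[C@@H](C)O[Si](CC)(CC)CC)OCCO1
F7 | step 12 | (2R,3S) diastereomer of 19 | OC(=O)[C@@H](c1ccc(CC[C@@H](C)O[Si](C)(C)C(C)(C)C)o1)[C@H](C=C)CC1(CC[C@@H](C)O[Si](CC)(CC)CC)OCCO1
F8 | step 12 | di(naphthalen-1-yl)methyl ester of F7 | O=C(OC(c1cccc2ccccc12)c1cccc2ccccc12)[C@@H](c1ccc(CC[C@@H](C)O[Si](C)(C)C(C)(C)C)o1)[C@H](C=C)CC1(CC[C@@H](C)O[Si](CC)(CC)CC)OCCO1
F9 | step 4 | (R)-{[4-(5-bromofuran-2-yl)butan-2-yl]oxy}(tert-butyl)dimethylsilane | Brc1ccc(CC[C@@H](C)O[Si](C)(C)C(C)(C)C)o1
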